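**Plan**
- Retrosynthesis: the three benzyl ethers and the dioxolane are removed first; ring B is then opened at its C1–C2 bond (retro-6π) and the resulting dienylketene is folded back into a cyclobutenone by re-forming the four-membered C1–C4 bond.
- That cyclobutenone is cut at the O5–acyl bond (ring A acid chloride) and at the bond from its quaternary carbon to C3 of the crotonate (alkenylmagnesium plus benzyloxy methyl cyclobutenedione).
- Forward: ring A acid chloride from methyl orsellinate (5 steps), the dione from squaric acid (3 steps), the (E)-iodocrotonate from methyl but-2-ynoate (2 steps); Grignard addition, O-acylation, then thermolysis builds ring B last; acetal hydrolysis and hydrogenolysis finish.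
- Enabling feature: ring B is a hexasubstituted benzene with oxygens on C2, C4 and C5. O2 (free) and O5 (acylated) are para, a hydroquinone pair, and O4 is ortho to O5. They map onto the ketene oxygen, the acyloxy oxygen on the quaternary carbon and the squarate ether oxygen.
- Stereochemistry: the target has no stereocentre. Only the E geometry of the alkenyl unit matters; it comes from a syn-stannylcupration and is retained through iododestannylation and iodine–magnesium exchange. The racemic quaternary centre is erased in the ring expansion.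

Key step: step 13

Remark: every intermediate that carries the quaternary cyclobutenone carbon (or the sp3 carbon of the transient dienone) is racemic; one enantiomer is drawn in its SMILES.

Step 1
Reactants: 1 squaric acid
Product: 2 3,4-bis(benzyloxy)cyclobut-3-ene-1,2-dione (dibenzyl squarate)
Conditions: BnOH, toluene, reflux, azeotropic removal of water
Reagents that add atoms: benzyl alcohol, OCc1ccccc1
Why: Self-catalysed esterification of the strongly acidic vinylogous diacid, driven to the diester by continuous removal of water.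

Step 2
Reactants: 2 3,4-bis(benzyloxy)cyclobut-3-ene-1,2-dione
Product: 3 2,3-bis(benzyloxy)-4-hydroxy-4-methylcyclobut-2-en-1-one (racemic)
Conditions: MeLi, THF, −78 °C; aq. NH4Cl
Reagents that add atoms: methyllithium, [Li]C
Why: 1,2-Addition of an organolithium to one carbonyl of a squarate diester at low temperature is the standard first stage of cyclobutenedione synthesis; the carbinol centre forms as a racemate and disappears in step 3.

Step 3
Reactants: 3 2,3-bis(benzyloxy)-4-hydroxy-4-methylcyclobut-2-en-1-one
Product: 4 3-(benzyloxy)-4-methylcyclobut-3-ene-1,2-dione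
Conditions: conc. aq. HCl (cat.), CH2Cl2, rt
Reagents that add atoms: water, O (supplies the new carbonyl oxygen; the hydroxyl oxygen of 3 leaves as water)
Why: Acid-catalysed ionisation of the tertiary allylic alcohol, capture of the benzyloxy-stabilised cation by water and loss of benzyl alcohol should give the vinylogous ester dione, the usual transposition of squarate adducts.

Step 4
Reactants: 5 methyl but-2-ynoate
Product: 6 methyl (E)-3-(trimethylstannyl)but-2-enoate
Conditions: Me3SnSnMe3, MeLi, THF, −20 °C; PhSCu; then 5, MeOH, −100 °C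
Reagents that add atoms: hexamethylditin, C[Sn](C)(C)[Sn](C)(C)C
Why: Kinetic syn-stannylcupration of the ynoate with in situ protonation puts tin and hydrogen on the same side, so tin is trans to the ester (E), a geometry that anti-hydroiodination of the ynoate cannot give and that later keeps the tertiary alkoxide away from the ester.

Step 5
Reactants: 6 methyl (E)-3-(trimethylstannyl)but-2-enoate
Product: 7 methyl (E)-3-iodobut-2-enoate
Conditions: I2, CH2Cl2, 0 °C
Reagents that add atoms: iodine, II
Why: Iododestannylation of an alkenylstannane is an ipso substitution that retains the double-bond geometry.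

Step 6
Reactants: 8 methyl orsellinate (methyl 2,4-dihydroxy-6-methylbenzoate)
Product: 10 methyl 3-formyl-2,4-dihydroxy-6-methylbenzoate, via α-chloro ether 9 (not isolated)
Conditions: Cl2CHOMe, TiCl4, CH2Cl2, 0 °C; then H2O
Reagents that add atoms: dichloromethyl methyl ether, COC(Cl)Cl; water, O
Why: Rieche formylation of the electron-rich ring; titanium bound to the phenoxide oxygens should deliver the electrophile to C3, the carbon flanked by both hydroxyls, where the aldehyde is chelated on both sides, with the C5 isomer expected as a separable minor product.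

Step 7
Reactants: 10 methyl 3-formyl-2,4-dihydroxy-6-methylbenzoate
Product: 11 methyl 2,4-bis(benzyloxy)-3-formyl-6-methylbenzoate
Conditions: BnBr, K2CO3, DMF, 60 °C
Reagents that add atoms: benzyl bromide, BrCc1ccccc1
Why: Williamson etherification of both phenols; warm DMF is enough to alkylate the doubly hydrogen-bonded 2-hydroxyl.

Step 8
Reactants: 11 methyl 2,4-bis(benzyloxy)-3-formyl-6-methylbenzoate
Product: 12 methyl 2,4-bis(benzyloxy)-3-(1,3-dioxolan-2-yl)-6-methylbenzoate
Conditions: HOCH2CH2OH, p-TsOH (cat.), toluene, reflux, azeotropic removal of water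
Reagents that add atoms: ethylene glycol, OCCO
Why: Acid-catalysed acetalisation masks the non-enolisable aldehyde before the strongly basic ester hydrolysis and the alkoxide acylation.

Step 9
Reactants: 12 methyl 2,4-bis(benzyloxy)-3-(1,3-dioxolan-2-yl)-6-methylbenzoate
Product: 13 2,4-bis(benzyloxy)-3-(1,3-dioxolan-2-yl)-6-methylbenzoic acid
Conditions: KOH, DMSO/H2O, 90 °C; then cold 1 M aq. HCl to pH 4
Reagents that add atoms: potassium hydroxide, [K+].[OH-]
Why: Saponification of the di-ortho-substituted benzoate needs hot hydroxide in a dipolar solvent, which the dioxolane and benzyl ethers tolerate, and the acidification is kept cold and mild to spare the acetal.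

Step 10
Reactants: 13 2,4-bis(benzyloxy)-3-(1,3-dioxolan-2-yl)-6-methylbenzoic acid
Product: 14 2,4-bis(benzyloxy)-3-(1,3-dioxolan-2-yl)-6-methylbenzoyl chloride
Conditions: Me2C=C(Cl)NMe2, CH2Cl2, 0 °C to rt; used crude
Reagents that add atoms: 1-chloro-N,N,2-trimethylprop-1-en-1-amine, CC(C)=C(Cl)N(C)C
Why: The α-chloroenamine turns carboxylic acids into acid chlorides under neutral conditions without releasing HCl, so the acid-labile dioxolane should survive.

Step 11
Reactants: 7 methyl (E)-3-iodobut-2-enoate; 4 3-(benzyloxy)-4-methylcyclobut-3-ene-1,2-dione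
Product: 16 methyl (E)-3-[2-(benzyloxy)-1-hydroxy-3-methyl-4-oxocyclobut-2-en-1-yl]but-2-enoate (racemic), via alkenylmagnesium chloride 15 (not isolated)
Conditions: iPrMgCl·LiCl, THF, −40 °C; then 4, −78 to −40 °C; aq. NH4Cl
Reagents that add atoms: none
Why: Iodine–magnesium exchange on a β-iodoenoate is fast at low temperature and retains geometry, and the Grignard reagent should add 1,2 to the ketone-like carbonyl next to the benzyloxy-bearing carbon rather than to the vinylogous ester carbonyl, forming the quaternary centre as a racemate while the E geometry prevents lactonisation of the alkoxide onto the ester.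

Step 12
Reactants: 16 methyl (E)-3-[2-(benzyloxy)-1-hydroxy-3-methyl-4-oxocyclobut-2-en-1-yl]but-2-enoate; 14 2,4-bis(benzyloxy)-3-(1,3-dioxolan-2-yl)-6-methylbenzoyl chloride
Product: 18 2-(benzyloxy)-1-[(E)-4-methoxy-4-oxobut-2-en-2-yl]-3-methyl-4-oxocyclobut-2-en-1-yl 2,4-bis(benzyloxy)-3-(1,3-dioxolan-2-yl)-6-methylbenzoate (racemic), via lithium alkoxide 17 (not isolated)
Conditions: LiN(SiMe3)2, THF, −78 °C; then 14, −78 to 0 °C
Reagents that add atoms: none
Why: O-Acylation of a lithium tert-alkoxide by an aroyl chloride; di-ortho-substituted, electron-rich aroyl chlorides are known to acylate hindered lithium alkoxides, and the alkoxide is the same species that is routinely trapped after organolithium addition to cyclobutenediones.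

Step 13
Reactants: 18 2-(benzyloxy)-1-[(E)-4-methoxy-4-oxobut-2-en-2-yl]-3-methyl-4-oxocyclobut-2-en-1-yl 2,4-bis(benzyloxy)-3-(1,3-dioxolan-2-yl)-6-methylbenzoate
Product: 21 methyl 4-(benzyloxy)-5-{[2,4-bis(benzyloxy)-3-(1,3-dioxolan-2-yl)-6-methylbenzoyl]oxy}-2-hydroxy-3,6-dimethylbenzoate, via dienylketene 19 (not isolated), via cyclohexadienone 20 (not isolated)
Conditions: toluene (degassed, 0.01 M), 110 °C, argon
Reagents that add atoms: none
Why: Heat should break the C1–C4 bond of the four-membered ring in a conrotatory 4π opening to give dienylketene 19, whose ketene carbon then bonds to the ester-bearing CH terminus in a thermally allowed disrotatory 6π electrocyclisation that closes the six-membered carbocycle; dienone 20, a β-keto ester, enolises to the phenol. The closest known reaction type is the Moore ring expansion of 4-alkenylcyclobutenones carrying a hydroxy, alkoxy, silyloxy or acyloxy group on C4 to hydroquinones and their mono-protected derivatives. No stereocentre remains, since the quaternary carbon becomes the sp2 C5 and the sp3 carbon of 20 is lost on aromatisation. The selectivity required is torquoselectivity: the alkenyl group must turn inward, and the acyloxy oxygen on C4, a lone-pair donor, prefers outward rotation, while a ketene of the wrong geometry should mostly revert to 18. The E enoate puts hydrogen rather than the ester on the inside of the closing terminus, so closure is not slowed. The three oxygens are fixed by origin (ketene oxygen as O2–H, squarate ether as O4–Bn, acyloxy as O5), so the depside ester is placed without any phenol differentiation.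

Step 14
Reactants: 21 methyl 4-(benzyloxy)-5-{[2,4-bis(benzyloxy)-3-(1,3-dioxolan-2-yl)-6-methylbenzoyl]oxy}-2-hydroxy-3,6-dimethylbenzoate
Product: 22 methyl 4-(benzyloxy)-5-{[2,4-bis(benzyloxy)-3-formyl-6-methylbenzoyl]oxy}-2-hydroxy-3,6-dimethylbenzoate
Conditions: 1 M aq. HCl, THF, rt
Reagents that add atoms: water, O
Why: Acid-catalysed hydrolysis of the electron-rich aryl dioxolane should be fast under conditions that leave the aryl ester, the methyl ester and the benzyl ethers untouched.

Step 15
Reactants: 22 methyl 4-(benzyloxy)-5-{[2,4-bis(benzyloxy)-3-formyl-6-methylbenzoyl]oxy}-2-hydroxy-3,6-dimethylbenzoate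
Product: 23 methyl 5-[(3-formyl-2,4-dihydroxy-6-methylbenzoyl)oxy]-2,4-dihydroxy-3,6-dimethylbenzoate (target)
Conditions: H2 (1 atm), 10% Pd/C, EtOAc, rt, stopped at complete debenzylation
Reagents that add atoms: none
Why: Hydrogenolysis of the three aryl benzyl ethers over palladium should be much faster than reduction of the hindered aldehyde, which becomes hydrogen-bonded on both sides once its flanking phenols are freed.

**Compound list**
1 | squaric acid | OC1=C(O)C(=O)C1=O | starting material
2 | 3,4-bis(benzyloxy)cyclobut-3-ene-1,2-dione | O=C1C(=O)C(OCc2ccccc2)=C1OCc1ccccc1 | intermediate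
3 | 2,3-bis(benzyloxy)-4-hydroxy-4-methylcyclobut-2-en-1-one (racemic) | C[C@]1(O)C(OCc2ccccc2)=C(OCc2ccccc2)C1=O | intermediate
4 | 3-(benzyloxy)-4-methylcyclobut-3-ene-1,2-dione | CC1=C(OCc2ccccc2)C(=O)C1=O | intermediate
5 | methyl but-2-ynoate | CC#CC(=O)OC | starting material
6 | methyl (E)-3-(trimethylstannyl)but-2-enoate | C[Sn](C)(C)/C(C)=C/C(=O)OC | intermediate
7 | methyl (E)-3-iodobut-2-enoate | I/C(C)=C/C(=O)OC | intermediate
8 | methyl orsellinate (methyl 2,4-dihydroxy-6-methylbenzoate) | COC(=O)c1c(C)cc(O)cc1O | starting material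
9 | methyl 3-[chloro(methoxy)methyl]-2,4-dihydroxy-6-methylbenzoate (titanium-bound, not isolated) | COC(=O)c1c(C)cc(O)c(C(Cl)OC)c1O | intermediate
10 | methyl 3-formyl-2,4-dihydroxy-6-methylbenzoate | COC(=O)c1c(C)cc(O)c(C=O)c1O | intermediate
11 | methyl 2,4-bis(benzyloxy)-3-formyl-6-methylbenzoate | COC(=O)c1c(C)cc(OCc2ccccc2)c(C=O)c1OCc1ccccc1 | intermediate
12 | methyl 2,4-bis(benzyloxy)-3-(1,3-dioxolan-2-yl)-6-methylbenzoate | COC(=O)c1c(C)cc(OCc2ccccc2)c(C2OCCO2)c1OCc1ccccc1 | intermediate
13 | 2,4-bis(benzyloxy)-3-(1,3-dioxolan-2-yl)-6-methylbenzoic acid | OC(=O)c1c(C)cc(OCc2ccccc2)c(C2OCCO2)c1OCc1ccccc1 | intermediate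
14 | 2,4-bis(benzyloxy)-3-(1,3-dioxolan-2-yl)-6-methylbenzoyl chloride | ClC(=O)c1c(C)cc(OCc2ccccc2)c(C2OCCO2)c1OCc1ccccc1 | intermediate
15 | [(E)-4-methoxy-4-oxobut-2-en-2-yl]magnesium chloride, LiCl complex (not isolated) | Cl[Mg]/C(C)=C/C(=O)OC | intermediate
16 | methyl (E)-3-[2-(benzyloxy)-1-hydroxy-3-methyl-4-oxocyclobut-2-en-1-yl]but-2-enoate (racemic) | CC1=C(OCc2ccccc2)[C@](O)(/C(C)=C/C(=O)OC)C1=O | intermediate
17 | lithium alkoxide of 16 (not isolated) | CC1=C(OCc2ccccc2)[C@]([O-])(/C(C)=C/C(=O)OC)C1=O.[Li+] | intermediate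
18 | 2-(benzyloxy)-1-[(E)-4-methoxy-4-oxobut-2-en-2-yl]-3-methyl-4-oxocyclobut-2-en-1-yl 2,4-bis(benzyloxy)-3-(1,3-dioxolan-2-yl)-6-methylbenzoate (racemic) | CC1=C(OCc2ccccc2)[C@](OC(=O)c2c(C)cc(OCc3ccccc3)c(C3OCCO3)c2OCc2ccccc2)(/C(C)=C/C(=O)OC)C1=O | intermediate
19 | methyl (2E,4Z)-4-{[2,4-bis(benzyloxy)-3-(1,3-dioxolan-2-yl)-6-methylbenzoyl]oxy}-5-(benzyloxy)-3,6-dimethyl-7-oxohepta-2,4,6-trienoate (dienylketene, not isolated) | O=C=C(C)/C(OCc1ccccc1)=C(\C(C)=C\C(=O)OC)OC(=O)c1c(C)cc(OCc2ccccc2)c(C2OCCO2)c1OCc1ccccc1 | intermediate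
20 | methyl 5-{[2,4-bis(benzyloxy)-3-(1,3-dioxolan-2-yl)-6-methylbenzoyl]oxy}-4-(benzyloxy)-3,6-dimethyl-2-oxocyclohexa-3,5-diene-1-carboxylate (racemic, not isolated) | COC(=O)[C@H]1C(C)=C(OC(=O)c2c(C)cc(OCc3ccccc3)c(C3OCCO3)c2OCc2ccccc2)C(OCc2ccccc2)=C(C)C1=O | intermediate
21 | methyl 4-(benzyloxy)-5-{[2,4-bis(benzyloxy)-3-(1,3-dioxolan-2-yl)-6-methylbenzoyl]oxy}-2-hydroxy-3,6-dimethylbenzoate | COC(=O)c1c(C)c(OC(=O)c2c(C)cc(OCc3ccccc3)c(C3OCCO3)c2OCc2ccccc2)c(OCc2ccccc2)c(C)c1O | intermediate
22 | methyl 4-(benzyloxy)-5-{[2,4-bis(benzyloxy)-3-formyl-6-methylbenzoyl]oxy}-2-hydroxy-3,6-dimethylbenzoate | COC(=O)c1c(C)c(OC(=O)c2c(C)cc(OCc3ccccc3)c(C=O)c2OCc2ccccc2)c(OCc2ccccc2)c(C)c1O | intermediate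
23 | methyl 5-[(3-formyl-2,4-dihydroxy-6-methylbenzoyl)oxy]-2,4-dihydroxy-3,6-dimethylbenzoate | COC(=O)c1c(C)c(OC(=O)c2c(C)cc(O)c(C=O)c2O)c(O)c(C)c1O | target

**Step count and risks**

Total step count: 15. Longest linear sequence: 9 steps (steps 6, 7, 8, 9, 10, 12, 13, 14, 15, from methyl orsellinate 8).

The three steps most likely to fail:

Step 11. The ester-bearing alkenylmagnesium may form too slowly, condense with its own ester or lose its geometry before it reaches the dione. The fallback moves the ester carbon to the alcohol oxidation level so that a plain alkenyllithium can be used; it sets out from iodide 7 (with dione 4) and comes back at alcohol 16. Reduction of 7 with iBu2AlH (CH2Cl2, −78 °C) should give (E)-3-iodobut-2-en-1-ol F1, and TBSCl/imidazole should give tert-butyl{[(E)-3-iodobut-2-en-1-yl]oxy}dimethylsilane F2. Iodine–lithium exchange with t-BuLi (2 equiv, Et2O, −78 °C) and addition to 4 should give 3-(benzyloxy)-4-[(E)-4-{[tert-butyl(dimethyl)silyl]oxy}but-2-en-2-yl]-4-hydroxy-2-methylcyclobut-2-en-1-one F3. Bu4NF should free 3-(benzyloxy)-4-hydroxy-4-[(E)-4-hydroxybut-2-en-2-yl]-2-methylcyclobut-2-en-1-one F4. MnO2 should oxidise only the allylic primary alcohol to (E)-3-[2-(benzyloxy)-1-hydroxy-3-methyl-4-oxocyclobut-2-en-1-yl]but-2-enal F5. Pinnick oxidation (NaClO2, NaH2PO4, 2-methylbut-2-ene) should give (E)-3-[2-(benzyloxy)-1-hydroxy-3-methyl-4-oxocyclobut-2-en-1-yl]but-2-enoic acid F6, and Me3SiCHN2 in toluene/MeOH should return 16.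

Step 12. The hindered tertiary alkoxide may fail to attack the di-ortho-substituted aroyl chloride, or may ring-open or revert on warming before it is acylated. The fallback forms the depside ester on a phenol after the ring expansion; it sets out from alcohol 16 and comes back at 21. Thermolysis of free alcohol 16 (degassed toluene, 110 °C, argon), the parent Moore ring expansion, should give methyl 4-(benzyloxy)-2,5-dihydroxy-3,6-dimethylbenzoate F7. Acylation with 14 (Et3N, DMAP cat., CH2Cl2, 0 °C) should occur at O5, because O2–H is held in a hydrogen bond to the neighbouring methyl ester as in classical depside couplings, giving 21.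

Step 13. The acyloxy group may turn inward during ring opening or its carbonyl may capture the ketene, diverting material from the 6π closure. The fallback carries a silyl group on the quaternary oxygen through the ring expansion and exchanges it for the acyl group afterwards; it sets out from alcohol 16 and comes back at 21. TBSOTf/2,6-lutidine (CH2Cl2, −78 °C) should give methyl (E)-3-[2-(benzyloxy)-1-{[tert-butyl(dimethyl)silyl]oxy}-3-methyl-4-oxocyclobut-2-en-1-yl]but-2-enoate F8. Its thermolysis (toluene, 110 °C), in which the bulky, strongly donating silyloxy group rotates outward reliably, should give methyl 4-(benzyloxy)-5-{[tert-butyl(dimethyl)silyl]oxy}-2-hydroxy-3,6-dimethylbenzoate F9. Desilylative acylation with 14 and CsF in DMF should then give 21, with O5 still defined by its origin.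

**Further compounds**
F1 | step 11 | (E)-3-iodobut-2-en-1-ol | I/C(C)=C/CO
F2 | step 11 | tert-butyl{[(E)-3-iodobut-2-en-1-yl]oxy}dimethylsilane | I/C(C)=C/CO[Si](C)(C)C(C)(C)C
F3 | step 11 | 3-(benzyloxy)-4-[(E)-4-{[tert-butyl(dimethyl)silyl]oxy}but-2-en-2-yl]-4-hydroxy-2-methylcyclobut-2-en-1-one (racemic) | CC1=C(OCc2ccccc2)[C@](O)(/C(C)=C/CO[Si](C)(C)C(C)(C)C)C1=O
F4 | step 11 | 3-(benzyloxy)-4-hydroxy-4-[(E)-4-hydroxybut-2-en-2-yl]-2-methylcyclobut-2-en-1-one (racemic) | CC1=C(OCc2ccccc2)[C@](O)(/C(C)=C/CO)C1=O
F5 | step 11 | (E)-3-[2-(benzyloxy)-1-hydroxy-3-methyl-4-oxocyclobut-2-en-1-yl]but-2-enal (racemic) | CC1=C(OCc2ccccc2)[C@](O)(/C(C)=C/C=O)C1=O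
F6 | step 11 | (E)-3-[2-(benzyloxy)-1-hydroxy-3-methyl-4-oxocyclobut-2-en-1-yl]but-2-enoic acid (racemic) | CC1=C(OCc2ccccc2)[C@](O)(/C(C)=C/C(O)=O)C1=O
F7 | step 12 | methyl 4-(benzyloxy)-2,5-dihydroxy-3,6-dimethylbenzoate | COC(=O)c1c(C)c(O)c(OCc2ccccc2)c(C)c1O
F8 | step 13 | methyl (E)-3-[2-(benzyloxy)-1-{[tert-butyl(dimethyl)silyl]oxy}-3-methyl-4-oxocyclobut-2-en-1-yl]but-2-enoate (racemic) | CC1=C(OCc2ccccc2)[C@](O[Si](C)(C)C(C)(C)C)(/C(C)=C/C(=O)OC)C1=O
F9 | step 13 | methyl 4-(benzyloxy)-5-{[tert-butyl(dimethyl)silyl]oxy}-2-hydroxy-3,6-dimethylbenzoate | COC(=O)c1c(C)c(O[Si](C)(C)C(C)(C)C)c(OCc2ccccc2)c(C)c1O
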